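Assumption: the target has no stereocentre or other stereogenic element (it is achiral), so no stereocontrol is needed. Rings are lettered A–G from the 2,4,6-trihydroxyphenyl end (A) to the 3,4,5-trihydroxyphenyl end (G), and the four starting materials marked in the compound list are taken as commercial.

**Retrosynthetic overview**

1. The target comes from its octadeca-O-methyl ether by one global BBr3 demethylation. No ring is built: all seven benzene rings are bought, and only the six Ar–O–Ar bonds are made.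
2. Each ether bond is cut so that the di-ortho-oxygenated oxygen is the phenol nucleophile and the ring with free ortho positions (or an ortho-CHO) is the aryl bromide (Ullmann coupling).
3. The repeating B–C = D–E unit is one bifunctional dimer, with an aryl bromide on the B/D ring and an aldehyde on the C/E ring as a masked phenol (Dakin oxidation). It is used twice.
4. Joining order: B–O–C (dimer), then A–O–B, unmask, C–O–D (second dimer), unmask, E–O–F with a separately made F–O–G bromide (Chan–Lam), then demethylation.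

**Route**

Step 1
Reactants: 1 5-bromo-1,2,3-trimethoxybenzene
Product: 3 6-bromo-2,3,4-trimethoxybenzaldehyde, via alpha-chloro ether 2 (not isolated)
Conditions: Cl2CHOMe (1.5 equiv), TiCl4 (2.2 equiv), CH2Cl2, 0 °C to rt; then ice-water
Reagents that add atoms: dichloromethyl methyl ether COC(Cl)Cl; water O
Why: Rieche formylation (Friedel–Crafts-type SEAr) at the only kind of free ring position, which is ortho/para to methoxy groups, gives a single regioisomer after hydrolysis of the chloro ether on work-up.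

Step 2
Reactants: 3 6-bromo-2,3,4-trimethoxybenzaldehyde; 4 4-bromo-2,6-dimethoxyphenol
Product: 5 6-(4-bromo-2,6-dimethoxyphenoxy)-2,3,4-trimethoxybenzaldehyde
Conditions: CuI (10 mol%), picolinic acid (20 mol%), K3PO4 (2 equiv), DMSO, 80 °C, Ar; 3 in 1.3-fold excess
Reagents that add atoms: none
Why: Ullmann diaryl ether coupling that is chemoselective because the bromide of 3 is activated by the ortho-formyl group, whereas the bromide of 4 sits para to a phenoxide and that of the product is electron-rich and unactivated.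

Step 3
Reactants: 6 2,4,6-trimethoxyphenol; 5 6-(4-bromo-2,6-dimethoxyphenoxy)-2,3,4-trimethoxybenzaldehyde
Product: 7 6-[2,6-dimethoxy-4-(2,4,6-trimethoxyphenoxy)phenoxy]-2,3,4-trimethoxybenzaldehyde
Conditions: CuI (20 mol%), picolinic acid (40 mol%), K3PO4 (2 equiv), DMSO, 100 °C, Ar; 6 (1.5 equiv)
Reagents that add atoms: none
Why: Ullmann coupling with the picolinic acid ligand tolerates the di-ortho-substituted phenol, and the bromide of 5 has two free ortho positions.

Step 4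
Reactants: 7 6-[2,6-dimethoxy-4-(2,4,6-trimethoxyphenoxy)phenoxy]-2,3,4-trimethoxybenzaldehyde
Product: 9 6-[2,6-dimethoxy-4-(2,4,6-trimethoxyphenoxy)phenoxy]-2,3,4-trimethoxyphenol, via aryl formate 8 (not isolated)
Conditions: mCPBA (1.3 equiv), CH2Cl2, 0 °C to rt; aq. NaHCO3 wash; then K2CO3 (cat.), MeOH, 0 °C, Ar
Reagents that add atoms: mCPBA OOC(=O)c1cccc(Cl)c1
Why: Baeyer–Villiger (Dakin-type) oxidation in which the electron-rich 2,4,6-trioxygenated aryl group migrates to give the formate, which is then cleaved by methanolysis to the phenol.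

Step 5
Reactants: 9 6-[2,6-dimethoxy-4-(2,4,6-trimethoxyphenoxy)phenoxy]-2,3,4-trimethoxyphenol; 5 6-(4-bromo-2,6-dimethoxyphenoxy)-2,3,4-trimethoxybenzaldehyde
Product: 10 6-(4-{6-[2,6-dimethoxy-4-(2,4,6-trimethoxyphenoxy)phenoxy]-2,3,4-trimethoxyphenoxy}-2,6-dimethoxyphenoxy)-2,3,4-trimethoxybenzaldehyde
Conditions: CuI (20 mol%), picolinic acid (40 mol%), K3PO4 (2 equiv), DMSO, 100 °C, Ar; 5 (1.3 equiv)
Reagents that add atoms: none
Why: Ullmann coupling of the same type as step 3, with the hindered phenol as nucleophile and the unhindered bromide of the second dimer unit as electrophile.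

Step 6
Reactants: 10 6-(4-{6-[2,6-dimethoxy-4-(2,4,6-trimethoxyphenoxy)phenoxy]-2,3,4-trimethoxyphenoxy}-2,6-dimethoxyphenoxy)-2,3,4-trimethoxybenzaldehyde
Product: 12 6-(4-{6-[2,6-dimethoxy-4-(2,4,6-trimethoxyphenoxy)phenoxy]-2,3,4-trimethoxyphenoxy}-2,6-dimethoxyphenoxy)-2,3,4-trimethoxyphenol, via aryl formate 11 (not isolated)
Conditions: mCPBA (1.3 equiv), CH2Cl2, 0 °C to rt; aq. NaHCO3 wash; then K2CO3 (cat.), MeOH, 0 °C, Ar
Reagents that add atoms: mCPBA OOC(=O)c1cccc(Cl)c1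
Why: Second Baeyer–Villiger (Dakin-type) oxidation, working for the same reason as step 4 on the same 2,4,6-trioxygenated benzaldehyde motif.

Step 7
Reactants: 4 4-bromo-2,6-dimethoxyphenol; 13 (3,4,5-trimethoxyphenyl)boronic acid
Product: 14 5-bromo-1,3-dimethoxy-2-(3,4,5-trimethoxyphenoxy)benzene
Conditions: Cu(OAc)2 (20 mol%), pyridine (3 equiv), 4 Å MS, CH2Cl2, O2 (1 atm), rt; 13 (2 equiv)
Reagents that add atoms: none
Why: Chan–Lam oxidative O-arylation runs at room temperature, accepts di-ortho-substituted phenols and leaves the aryl bromide untouched.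

Step 8
Reactants: 12 6-(4-{6-[2,6-dimethoxy-4-(2,4,6-trimethoxyphenoxy)phenoxy]-2,3,4-trimethoxyphenoxy}-2,6-dimethoxyphenoxy)-2,3,4-trimethoxyphenol; 14 5-bromo-1,3-dimethoxy-2-(3,4,5-trimethoxyphenoxy)benzene
Product: 15 5-[6-(4-{6-[2,6-dimethoxy-4-(2,4,6-trimethoxyphenoxy)phenoxy]-2,3,4-trimethoxyphenoxy}-2,6-dimethoxyphenoxy)-2,3,4-trimethoxyphenoxy]-1,3-dimethoxy-2-(3,4,5-trimethoxyphenoxy)benzene (the octadeca-O-methyl ether of the target)
Conditions: CuI (30 mol%), picolinic acid (60 mol%), K3PO4 (2 equiv), DMSO, 110 °C, Ar; 14 (1.5 equiv)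
Reagents that add atoms: none
Why: Ullmann coupling of the same type as steps 3 and 5, since the bromide of 14 has two free ortho positions and no other reactive group remains.

Step 9
Reactants: 15 the octadeca-O-methyl ether of the target
Product: 16 5-[6-(4-{6-[2,6-dihydroxy-4-(2,4,6-trihydroxyphenoxy)phenoxy]-2,3,4-trihydroxyphenoxy}-2,6-dihydroxyphenoxy)-2,3,4-trihydroxyphenoxy]-2-(3,4,5-trihydroxyphenoxy)benzene-1,3-diol (CNP0292517.0)
Conditions: BBr3 (40 equiv), CH2Cl2, −78 °C to rt, 24 h; then MeOH/H2O, 0 °C; Sephadex LH-20 under Ar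
Reagents that add atoms: none
Why: Lewis-acid ether cleavage in which bromide attacks the methyl groups by SN2, removing all eighteen aryl methyl ethers while diaryl ether C–O bonds are inert to BBr3.

**Compound list**

1 | 5-bromo-1,2,3-trimethoxybenzene | COc1cc(Br)cc(OC)c1OC | starting material
2 | 1-bromo-2-[chloro(methoxy)methyl]-3,4,5-trimethoxybenzene | COC(Cl)c1c(Br)cc(OC)c(OC)c1OC | intermediate (not isolated; racemic)
3 | 6-bromo-2,3,4-trimethoxybenzaldehyde | O=Cc1c(Br)cc(OC)c(OC)c1OC | intermediate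
4 | 4-bromo-2,6-dimethoxyphenol | COc1cc(Br)cc(OC)c1O | starting material
5 | 6-(4-bromo-2,6-dimethoxyphenoxy)-2,3,4-trimethoxybenzaldehyde | O=Cc1c(Oc2c(OC)cc(Br)cc2OC)cc(OC)c(OC)c1OC | intermediate
6 | 2,4,6-trimethoxyphenol | COc1cc(OC)c(O)c(OC)c1 | starting material
7 | 6-[2,6-dimethoxy-4-(2,4,6-trimethoxyphenoxy)phenoxy]-2,3,4-trimethoxybenzaldehyde | O=Cc1c(Oc2c(OC)cc(Oc3c(OC)cc(OC)cc3OC)cc2OC)cc(OC)c(OC)c1OC | intermediate
8 | 6-[2,6-dimethoxy-4-(2,4,6-trimethoxyphenoxy)phenoxy]-2,3,4-trimethoxyphenyl formate | O=COc1c(Oc2c(OC)cc(Oc3c(OC)cc(OC)cc3OC)cc2OC)cc(OC)c(OC)c1OC | intermediate (not isolated)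
9 | 6-[2,6-dimethoxy-4-(2,4,6-trimethoxyphenoxy)phenoxy]-2,3,4-trimethoxyphenol | Oc1c(Oc2c(OC)cc(Oc3c(OC)cc(OC)cc3OC)cc2OC)cc(OC)c(OC)c1OC | intermediate
10 | 6-(4-{6-[2,6-dimethoxy-4-(2,4,6-trimethoxyphenoxy)phenoxy]-2,3,4-trimethoxyphenoxy}-2,6-dimethoxyphenoxy)-2,3,4-trimethoxybenzaldehyde | O=Cc1c(Oc2c(OC)cc(Oc3c(Oc4c(OC)cc(Oc5c(OC)cc(OC)cc5OC)cc4OC)cc(OC)c(OC)c3OC)cc2OC)cc(OC)c(OC)c1OC | intermediate
11 | 6-(4-{6-[2,6-dimethoxy-4-(2,4,6-trimethoxyphenoxy)phenoxy]-2,3,4-trimethoxyphenoxy}-2,6-dimethoxyphenoxy)-2,3,4-trimethoxyphenyl formate | O=COc1c(Oc2c(OC)cc(Oc3c(Oc4c(OC)cc(Oc5c(OC)cc(OC)cc5OC)cc4OC)cc(OC)c(OC)c3OC)cc2OC)cc(OC)c(OC)c1OC | intermediate (not isolated)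
12 | 6-(4-{6-[2,6-dimethoxy-4-(2,4,6-trimethoxyphenoxy)phenoxy]-2,3,4-trimethoxyphenoxy}-2,6-dimethoxyphenoxy)-2,3,4-trimethoxyphenol | Oc1c(Oc2c(OC)cc(Oc3c(Oc4c(OC)cc(Oc5c(OC)cc(OC)cc5OC)cc4OC)cc(OC)c(OC)c3OC)cc2OC)cc(OC)c(OC)c1OC | intermediate
13 | (3,4,5-trimethoxyphenyl)boronic acid | COc1cc(B(O)O)cc(OC)c1OC | starting material
14 | 5-bromo-1,3-dimethoxy-2-(3,4,5-trimethoxyphenoxy)benzene | COc1cc(Br)cc(OC)c1Oc1cc(OC)c(OC)c(OC)c1 | intermediate
15 | 5-[6-(4-{6-[2,6-dimethoxy-4-(2,4,6-trimethoxyphenoxy)phenoxy]-2,3,4-trimethoxyphenoxy}-2,6-dimethoxyphenoxy)-2,3,4-trimethoxyphenoxy]-1,3-dimethoxy-2-(3,4,5-trimethoxyphenoxy)benzene | COc1cc(Oc2c(OC)cc(Oc3c(Oc4c(OC)cc(Oc5c(Oc6c(OC)cc(Oc7c(OC)cc(OC)cc7OC)cc6OC)cc(OC)c(OC)c5OC)cc4OC)cc(OC)c(OC)c3OC)cc2OC)cc(OC)c1OC | intermediate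
16 | 5-[6-(4-{6-[2,6-dihydroxy-4-(2,4,6-trihydroxyphenoxy)phenoxy]-2,3,4-trihydroxyphenoxy}-2,6-dihydroxyphenoxy)-2,3,4-trihydroxyphenoxy]-2-(3,4,5-trihydroxyphenoxy)benzene-1,3-diol (CNP0292517.0) | Oc1cc(O)c(Oc2cc(O)c(Oc3cc(O)c(O)c(O)c3Oc3cc(O)c(Oc4cc(O)c(O)c(O)c4Oc4cc(O)c(Oc5cc(O)c(O)c(O)c5)c(O)c4)c(O)c3)c(O)c2)c(O)c1 | target

**Summary**

Total step count: 9.
Longest linear sequence: 8 steps (steps 1, 2, 3, 4, 5, 6, 8, 9); step 7 is a one-step side branch.

Steps most likely to fail: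

Step 2 (chemoselective Ullmann coupling with a bromophenol). The phenol 4 may couple with itself, or product 5 may be arylated further. The fallback sets out from 1 and 4 and comes back at 5. Compound 1 is converted by Br/Li exchange (n-BuLi, THF, −78 °C) and NFSI into 5-fluoro-1,2,3-trimethoxybenzene F1. This is lithiated between F and OMe (n-BuLi, THF, −78 °C) and quenched with DMF to give 6-fluoro-2,3,4-trimethoxybenzaldehyde F2. A copper-free SNAr of F2 with 4 (K2CO3, DMF, 120 °C) then gives 5; without copper the aryl bromide of 4 cannot react.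

Step 8 (Ullmann coupling of the large, hindered pentaaryl phenol 12 with the electron-rich bromide 14). The fallback sets out from 14 and comes back at 15. Compound 14 is converted by Br/Li exchange (n-BuLi, THF, −78 °C), B(OiPr)3 and aqueous acid into [3,5-dimethoxy-4-(3,4,5-trimethoxyphenoxy)phenyl]boronic acid F3. This is joined to 12 by a room-temperature Chan–Lam coupling (Cu(OAc)2, pyridine, 4 Å MS, CH2Cl2, O2), replacing the halide/Cu(I) manifold with an oxidative boron-based one.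

Step 9 (eighteen-fold demethylation and isolation of an air-sensitive polyphenol). The risks are incomplete cleavage and loss on purification. The fallback sets out from 15 and comes back at 16. After the BBr3 treatment and methanol quench the crude product is not purified but acetylated (Ac2O, pyridine, DMAP cat., rt) to the octadeca-O-acetate of 16 F4. This is stable, can be purified on silica and separated from under-demethylated material, and is then cleaved by acid methanolysis (AcCl in MeOH, rt, Ar) to 16.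

**Further compounds**

F1 | step 2 | 5-fluoro-1,2,3-trimethoxybenzene | COc1cc(F)cc(OC)c1OC
F2 | step 2 | 6-fluoro-2,3,4-trimethoxybenzaldehyde | O=Cc1c(F)cc(OC)c(OC)c1OC
F3 | step 8 | [3,5-dimethoxy-4-(3,4,5-trimethoxyphenoxy)phenyl]boronic acid | COc1cc(B(O)O)cc(OC)c1Oc1cc(OC)c(OC)c(OC)c1
F4 | step 9 | octadeca-O-acetate of 16 | CC(=O)Oc1cc(Oc2c(OC(C)=O)cc(Oc3c(Oc4c(OC(C)=O)cc(Oc5c(Oc6c(OC(C)=O)cc(Oc7c(OC(C)=O)cc(OC(C)=O)cc7OC(C)=O)cc6OC(C)=O)cc(OC(C)=O)c(OC(C)=O)c5OC(C)=O)cc4OC(C)=O)cc(OC(C)=O)c(OC(C)=O)c3OC(C)=O)cc2OC(C)=O)cc(OC(C)=O)c1OC(C)=O
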